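**Retrosynthetic overview**

1. The biaryl axis C8–C6'' is cut in the biosynthetic sense. C8 belongs to ring A of the 4'-methoxyflavone half and C6'' to ring A of the 4'-hydroxyflavone half, so the target is the hetero-dimer of the natural flavones acacetin and apigenin, joined by a Suzuki–Miyaura cross-coupling of an 8-boronate with a 6-iodide.
2. Enabling feature: each terminus is the CH carbon lying between two oxygens of a phloroglucinol-type ring A, and the hydrogen bond from 5-OH to the C4 carbonyl acts as a switch. With O5 benzylated, iodination goes to C8 (between O7 and ring oxygen O1); with 5-OH free, it goes to C6 (ortho to the phenol).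
3. No ring is formed in the route: rings A, B and C of both halves are bought complete in the monomers, and only the axis is made.
4. Five benzyl ethers mask the phenols and leave in one hydrogenolysis; the 4'''-methyl ether comes in with acacetin.

Key step: step 7

Assumption: the SMILES gives no descriptor for the C8–C6'' axis; this tetra-ortho-oxygenated axis should be configurationally stable, so the racemate is taken as the target and no step controls it.

**Step 1**
Reactants: 1 acacetin (5,7-dihydroxy-2-(4-methoxyphenyl)-4H-chromen-4-one)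
Product: 2 5,7-bis(benzyloxy)-2-(4-methoxyphenyl)-4H-chromen-4-one
Conditions: BnBr (3 equiv), K2CO3, DMF, 80 °C
Reagents that add atoms: benzyl bromide, BrCc1ccccc1
Why: Williamson ether synthesis, in which the acidic 7-OH is alkylated first and heating in DMF breaks the 5-OH···O=C4 chelate so that O5 is benzylated as well.

**Step 2**
Reactants: 2 5,7-bis(benzyloxy)-2-(4-methoxyphenyl)-4H-chromen-4-one
Product: 3 5,7-bis(benzyloxy)-8-iodo-2-(4-methoxyphenyl)-4H-chromen-4-one
Conditions: NIS (1.1 equiv), TFA (cat.), CH2Cl2/MeCN, 0 °C to rt
Reagents that add atoms: N-iodosuccinimide, O=C1CCC(=O)N1I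
Why: Electrophilic aromatic iodination, which in 5,7-dialkoxyflavones should go to C8 (the CH between O7 and O1), while the benzyl rings and the anisyl ring B, deactivated by conjugation with the pyranone, are far less nucleophilic.

**Step 3**
Reactants: 3 5,7-bis(benzyloxy)-8-iodo-2-(4-methoxyphenyl)-4H-chromen-4-one
Product: 4 5,7-bis(benzyloxy)-2-(4-methoxyphenyl)-8-(4,4,5,5-tetramethyl-1,3,2-dioxaborolan-2-yl)-4H-chromen-4-one
Conditions: B2pin2 (1.5 equiv), PdCl2(dppf) (5 mol%), KOAc, 1,4-dioxane, 90 °C
Reagents that add atoms: bis(pinacolato)diboron, CC1(C)OB(B2OC(C)(C)C(C)(C)O2)OC1(C)C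
Why: Miyaura borylation, with oxidative addition of zerovalent palladium into the C8–I bond, acetate-assisted boryl transfer from B2pin2 and reductive elimination; KOAc is too weak a base to start a Suzuki homocoupling of the product.

**Step 4**
Reactants: 5 apigenin (5,7-dihydroxy-2-(4-hydroxyphenyl)-4H-chromen-4-one)
Product: 6 7-(benzyloxy)-2-[4-(benzyloxy)phenyl]-5-hydroxy-4H-chromen-4-one
Conditions: BnBr (2.2 equiv), K2CO3, DMF, rt
Reagents that add atoms: benzyl bromide, BrCc1ccccc1
Why: Williamson ether synthesis selective for the acidic 7-OH and 4'-OH, because the 5-OH is held in a hydrogen bond to the C4 carbonyl and should not be alkylated at room temperature.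

**Step 5**
Reactants: 6 7-(benzyloxy)-2-[4-(benzyloxy)phenyl]-5-hydroxy-4H-chromen-4-one
Product: 7 7-(benzyloxy)-2-[4-(benzyloxy)phenyl]-5-hydroxy-6-iodo-4H-chromen-4-one
Conditions: BnMe3N+ ICl2− (1.05 equiv), CaCO3, CH2Cl2/MeOH, rt
Reagents that add atoms: benzyltrimethylammonium dichloroiodate, C[N+](C)(C)Cc1ccccc1.Cl[I-]Cl
Why: Electrophilic iodination of a phenol, in which the free 5-OH should direct iodine to its only ortho CH, C6 (the known outcome for 5-hydroxy-7-alkoxyflavones with this reagent), while the aryl ethers of ring B do not react without a Lewis acid.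

**Step 6**
Reactants: 7 7-(benzyloxy)-2-[4-(benzyloxy)phenyl]-5-hydroxy-6-iodo-4H-chromen-4-one
Product: 8 5,7-bis(benzyloxy)-2-[4-(benzyloxy)phenyl]-6-iodo-4H-chromen-4-one
Conditions: BnBr (1.5 equiv), K2CO3, DMF, 70 °C
Reagents that add atoms: benzyl bromide, BrCc1ccccc1
Why: Williamson ether synthesis under heating to open the chelate, which removes the phenol that would otherwise sit as an electron-rich phenoxide next to the C–I bond and slow the coupling.

**Step 7**
Reactants: 4 5,7-bis(benzyloxy)-2-(4-methoxyphenyl)-8-(4,4,5,5-tetramethyl-1,3,2-dioxaborolan-2-yl)-4H-chromen-4-one; 8 5,7-bis(benzyloxy)-2-[4-(benzyloxy)phenyl]-6-iodo-4H-chromen-4-one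
Product: 9 5,7-bis(benzyloxy)-8-{5,7-bis(benzyloxy)-2-[4-(benzyloxy)phenyl]-4-oxo-4H-chromen-6-yl}-2-(4-methoxyphenyl)-4H-chromen-4-one (racemic about the new axis)
Conditions: Pd(OAc)2 (10 mol%), SPhos (2-dicyclohexylphosphino-2',6'-dimethoxybiphenyl, 20 mol%), K3PO4 (3 equiv), toluene/H2O (10:1), degassed, 100 °C
Reagents that add atoms: none
Why: Suzuki–Miyaura cross-coupling, in which zerovalent palladium formed from Pd(OAc)2 and SPhos adds oxidatively into the C6–I bond of 8, the boronate 4 (activated by phosphate and water) transfers its C8 aryl group to palladium, and reductive elimination forms the C8–C6'' bond. The closest known reaction types are the Suzuki–Miyaura synthesis of tetra-ortho-substituted biaryls with dialkylbiarylphosphine ligands and the coupling of iodoflavones with flavonyl boronates to C–C linked biflavones. No ring is closed. No stereocentre is formed; the new axis arises as the racemate, which the assumption allows. The step needs cross-coupling instead of homo-coupling and bond formation only at C8 and C6'', and both are secured by where boron and iodine were placed through the O5 switch in steps 2 and 5. Oxidative addition into Ar–I should leave the benzyl ethers and the flavone enones untouched, and the bulky electron-rich ligand should speed transmetalation and reductive elimination enough to outrun protodeboronation of the di-ortho-oxygenated boronate, helped by the four ortho substituents being oxygens and not carbon groups.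

**Step 8**
Reactants: 9 5,7-bis(benzyloxy)-8-{5,7-bis(benzyloxy)-2-[4-(benzyloxy)phenyl]-4-oxo-4H-chromen-6-yl}-2-(4-methoxyphenyl)-4H-chromen-4-one
Product: 10 5,7-dihydroxy-8-[5,7-dihydroxy-2-(4-hydroxyphenyl)-4-oxo-4H-chromen-6-yl]-2-(4-methoxyphenyl)-4H-chromen-4-one (target)
Conditions: H2 (1 atm), Pd/C, THF/MeOH, rt
Reagents that add atoms: none
Why: Catalytic hydrogenolysis of the five benzyl aryl ethers, under which the aryl methyl ether is inert and the C2=C3 bonds of the two flavones, being vinylogous esters conjugated with aryl groups, should not be reduced at ambient pressure and temperature.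

**Compound list**

1 | acacetin, 5,7-dihydroxy-2-(4-methoxyphenyl)-4H-chromen-4-one | COc1ccc(-c2cc(=O)c3c(O)cc(O)cc3o2)cc1 | starting material
2 | 5,7-bis(benzyloxy)-2-(4-methoxyphenyl)-4H-chromen-4-one | COc1ccc(-c2cc(=O)c3c(OCc4ccccc4)cc(OCc4ccccc4)cc3o2)cc1 | intermediate
3 | 5,7-bis(benzyloxy)-8-iodo-2-(4-methoxyphenyl)-4H-chromen-4-one | COc1ccc(-c2cc(=O)c3c(OCc4ccccc4)cc(OCc4ccccc4)c(I)c3o2)cc1 | intermediate
4 | 5,7-bis(benzyloxy)-2-(4-methoxyphenyl)-8-(4,4,5,5-tetramethyl-1,3,2-dioxaborolan-2-yl)-4H-chromen-4-one | COc1ccc(-c2cc(=O)c3c(OCc4ccccc4)cc(OCc4ccccc4)c(B4OC(C)(C)C(C)(C)O4)c3o2)cc1 | intermediate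
5 | apigenin, 5,7-dihydroxy-2-(4-hydroxyphenyl)-4H-chromen-4-one | O=c1cc(-c2ccc(O)cc2)oc2cc(O)cc(O)c12 | starting material
6 | 7-(benzyloxy)-2-[4-(benzyloxy)phenyl]-5-hydroxy-4H-chromen-4-one | O=c1cc(-c2ccc(OCc3ccccc3)cc2)oc2cc(OCc3ccccc3)cc(O)c12 | intermediate
7 | 7-(benzyloxy)-2-[4-(benzyloxy)phenyl]-5-hydroxy-6-iodo-4H-chromen-4-one | O=c1cc(-c2ccc(OCc3ccccc3)cc2)oc2cc(OCc3ccccc3)c(I)c(O)c12 | intermediate
8 | 5,7-bis(benzyloxy)-2-[4-(benzyloxy)phenyl]-6-iodo-4H-chromen-4-one | O=c1cc(-c2ccc(OCc3ccccc3)cc2)oc2cc(OCc3ccccc3)c(I)c(OCc3ccccc3)c12 | intermediate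
9 | 5,7-bis(benzyloxy)-8-{5,7-bis(benzyloxy)-2-[4-(benzyloxy)phenyl]-4-oxo-4H-chromen-6-yl}-2-(4-methoxyphenyl)-4H-chromen-4-one, racemic about the axis | COc1ccc(-c2cc(=O)c3c(OCc4ccccc4)cc(OCc4ccccc4)c(-c4c(OCc5ccccc5)cc5oc(-c6ccc(OCc7ccccc7)cc6)cc(=O)c5c4OCc4ccccc4)c3o2)cc1 | intermediate
10 | 5,7-dihydroxy-8-[5,7-dihydroxy-2-(4-hydroxyphenyl)-4-oxo-4H-chromen-6-yl]-2-(4-methoxyphenyl)-4H-chromen-4-one, racemic about the axis | COc1ccc(-c2cc(=O)c3c(O)cc(O)c(-c4c(O)cc5oc(-c6ccc(O)cc6)cc(=O)c5c4O)c3o2)cc1 | target

**Step count and risks**

Total step count: 8.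
Longest linear sequence: 5 steps (steps 1, 2, 3, 7, 8 from acacetin; the apigenin branch, steps 4, 5, 6, 7, 8, is equally long).

Steps most likely to fail:

1. Step 7. Transmetalation at the boron centre flanked by two oxygens, and reductive elimination to a tetra-ortho-substituted axis, may be slower than hydrolytic protodeboronation of 4 and hydrodeiodination of 8, so the coupling could stall. The fallback is the classical copper-mediated mixed Ullmann coupling of two iodoflavones, which needs no boron. It sets out from iodide 3 (leaving out step 3) and iodide 8, which are heated with activated copper bronze in DMF at about 150 °C. The hetero-coupled product should form beside the two homo-dimers and be separated by chromatography, and the fallback comes back to the route at 9. It makes no compound outside the list (F0).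

2. Step 3. At the hindered palladium–C8 centre, reduction to the deiodinated flavone may outrun boryl transfer, and the boronate may lose boron on silica during isolation. The fallback replaces the boron route by a Negishi coupling, the established alternative for tetra-ortho-substituted biaryls. It sets out from 3, which is treated with zinc dust and LiCl in THF at 50 °C, conditions that tolerate the flavone carbonyl. This should give [5,7-bis(benzyloxy)-2-(4-methoxyphenyl)-4-oxo-4H-chromen-8-yl]zinc iodide F1, which is not isolated. F1 is coupled with iodide 8 using Pd2(dba)3 and RuPhos (2-dicyclohexylphosphino-2',6'-diisopropoxybiphenyl) in THF/NMP at 70 °C. The fallback comes back to the route at 9, bypassing 4 and step 7.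

3. Step 8. Partial saturation of the C2–C3 double bonds to flavanones, or stalling at the benzyl ethers that flank the axis, may give mixtures. The fallback is a Lewis-acid debenzylation in place of hydrogenation. It sets out from 9, which is treated with excess BCl3 and pentamethylbenzene as cation scavenger in CH2Cl2 at −78 °C, and it comes back to the route at 10. The 4'''-methyl ether is not chelated to a carbonyl and should survive, and no reduction can occur. It makes no compound outside the list (F0).

**Further compounds**

F0 | step 7 | none | none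
F1 | step 3 | [5,7-bis(benzyloxy)-2-(4-methoxyphenyl)-4-oxo-4H-chromen-8-yl]zinc iodide | COc1ccc(-c2cc(=O)c3c(OCc4ccccc4)cc(OCc4ccccc4)c([Zn]I)c3o2)cc1
F0 | step 8 | none | none
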